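**Strategy.** The oxane is opened at O1–C6 and its side chain cut at the first CH2–CH2 bond, leaving a six-carbon hydroxy acid. C2 (chain) and C6 (ring B) are equatorial and the C4 acetate axial, so the oxygens on C2 and C4 form a syn-1,3-diol, the cis pattern of meso cis-3,5-bis(tert-butyldimethylsilyloxy)cyclohexanone made from phloroglucinol. One catalytic enantioselective Baeyer–Villiger oxidation of this ketone cleaves one enantiotopic C(=O)–CH2 bond, forms the C–O bond, expands the ring to the oxepan-2-one and fixes both carbinol centres. The lactone carbonyl becomes C6, its OCH2 carbon the first chain carbon towards ring A, and C6 is set last by axial hydride delivery.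

Key step: step 4

Remark: the sense of enantiotopic discrimination by the scandium complex cannot be predicted for this substrate, so the ligand antipode that gives the (4S,6R)-lactone is assumed to be chosen after one analytical run; alcohol 9 is taken as purchasable (otherwise two routine steps from vanillin).

Step 1
Reactants: 1 phloroglucinol
Product: 2 all-cis-cyclohexane-1,3,5-triol
Conditions: H2 (100 bar), 5% Rh/Al2O3, EtOH, 60 °C; recrystallisation
Reagents that add atoms: none
Why: Heterogeneous arene hydrogenation delivers all hydrogens from the catalyst-bound face, so the all-cis meso triol should dominate and no absolute stereochemistry is involved.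

Step 2
Reactants: 2 all-cis-cyclohexane-1,3,5-triol
Product: 3 all-cis-3,5-bis(tert-butyldimethylsilyloxy)cyclohexan-1-ol
Conditions: TBSCl (2.0 equiv), imidazole, DMF, 0 °C → rt; chromatography
Reagents that add atoms: tert-butyldimethylsilyl chloride, CC(C)(C)[Si](C)(C)Cl
Why: Imidazole-promoted silylation of three equivalent secondary hydroxyls is statistical, so two equivalents of TBSCl should make the achiral bis-ether the main product, with mono- and tris-ethers separated and recycled.

Step 3
Reactants: 3 all-cis-3,5-bis(tert-butyldimethylsilyloxy)cyclohexan-1-ol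
Product: 4 (3R,5S)-3,5-bis(tert-butyldimethylsilyloxy)cyclohexan-1-one (meso)
Conditions: Dess–Martin periodinane, CH2Cl2, rt
Reagents that add atoms: none
Why: Dess–Martin oxidation of the remaining secondary alcohol is neutral and base-free, which should avoid E1cB loss of the β-silyloxy groups.

Step 4
Reactants: 4 (3R,5S)-3,5-bis(tert-butyldimethylsilyloxy)cyclohexan-1-one
Product: 6 (4S,6R)-4,6-bis(tert-butyldimethylsilyloxy)oxepan-2-one, via Criegee adduct 5 (not isolated)
Conditions: Sc(OTf)3 (5 mol %), C2-symmetric chiral N,N'-dioxide ligand (bis-N-oxide of propane-1,3-diyl-linked bis[pipecolic acid 2,6-diisopropylanilide], 6 mol %), mCPBA (1.2 equiv), EtOAc, −20 °C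
Reagents that add atoms: 3-chloroperoxybenzoic acid (mCPBA), OOC(=O)c1cccc(Cl)c1
Why: The scandium-activated ketone adds the peracid to give Criegee adduct 5, and in the chiral pocket of the N,N'-dioxide complex only one of the two enantiotopic α-CH2 groups can lie antiperiplanar to the O–O bond and migrate as 3-chlorobenzoate leaves (Baeyer–Villiger oxidation). The closest known reaction type is the catalytic enantioselective Baeyer–Villiger desymmetrisation of meso cis-3,5-disubstituted and prochiral 4-substituted cyclohexanones by chiral scandium N,N'-dioxide complexes or by cyclohexanone monooxygenases. The oxepan-2-one ring arises by a one-atom ring expansion through a 1,2-shift with retention at the migrating carbon, not by a cyclisation, so no closure mode has to be met. Both carbinol centres already exist in the meso ketone with their cis relationship fixed by the substrate, and the catalyst alone decides which becomes C4 and which C6, that is, the absolute configuration (4S,6R). The step needs only enantiotopic-group selectivity, because both candidate migrating carbons are CH2 groups of equal migratory aptitude held in one diequatorial chair. The silyl ethers are bulky and weakly coordinating, so they should not displace the ligand from scandium and they enlarge the steric difference the catalyst has to read.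

Step 5
Reactants: 6 (4S,6R)-4,6-bis(tert-butyldimethylsilyloxy)oxepan-2-one
Product: 7 (3S,5R)-3,5-bis(tert-butyldimethylsilyloxy)-6-hydroxy-N-methoxy-N-methylhexanamide
Conditions: MeNHOMe·HCl, AlMe3, CH2Cl2, 0 °C → rt; aqueous Rochelle salt
Reagents that add atoms: N,O-dimethylhydroxylamine hydrochloride, CNOC.Cl
Why: Aluminium amide aminolysis of the lactone (Weinreb amide formation) opens the ring without strong base, which should exclude double addition, enolisation and 1,2-silyl migration to the liberated primary oxygen, and it touches neither stereocentre.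

Step 6
Reactants: 7 (3S,5R)-3,5-bis(tert-butyldimethylsilyloxy)-6-hydroxy-N-methoxy-N-methylhexanamide
Product: 8 (3S,5R)-3,5-bis(tert-butyldimethylsilyloxy)-N-methoxy-N-methyl-6-oxohexanamide
Conditions: Dess–Martin periodinane, CH2Cl2, 0 °C → rt
Reagents that add atoms: none
Why: Dess–Martin oxidation of the primary alcohol gives the α-silyloxy aldehyde without base, so the adjacent stereocentre should not epimerise.

Step 7
Reactants: 9 [4-(benzyloxy)-3-methoxyphenyl]methanol
Product: 10 [4-(benzyloxy)-3-methoxybenzyl]triphenylphosphonium bromide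
Conditions: PPh3·HBr, MeCN, reflux
Reagents that add atoms: triphenylphosphine hydrobromide, Br.P(c1ccccc1)(c1ccccc1)c1ccccc1
Why: The electron-rich benzylic alcohol ionises under the mild acid and the benzylic cation is captured by triphenylphosphine (phosphonium salt formation from a benzylic alcohol).

Step 8
Reactants: 10 [4-(benzyloxy)-3-methoxybenzyl]triphenylphosphonium bromide; 8 (3S,5R)-3,5-bis(tert-butyldimethylsilyloxy)-N-methoxy-N-methyl-6-oxohexanamide
Product: 12 (3S,5R)-7-[4-(benzyloxy)-3-methoxyphenyl]-3,5-bis(tert-butyldimethylsilyloxy)-N-methoxy-N-methylhept-6-enamide (E/Z mixture), via ylide 11 (not isolated)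
Conditions: 10, NaN(SiMe3)2, THF, 0 °C; then 8, −78 °C → rt
Reagents that add atoms: none
Why: Wittig olefination with the semi-stabilised benzylic ylide is fast at low temperature, the ylide is too weak a base to enolise the aldehyde or the amide, and the alkene geometry is irrelevant because step 9 saturates it.

Step 9
Reactants: 12 (3S,5R)-7-[4-(benzyloxy)-3-methoxyphenyl]-3,5-bis(tert-butyldimethylsilyloxy)-N-methoxy-N-methylhept-6-enamide
Product: 13 (3S,5S)-7-[4-(benzyloxy)-3-methoxyphenyl]-3,5-bis(tert-butyldimethylsilyloxy)-N-methoxy-N-methylheptanamide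
Conditions: H2 (1 atm), 10% Pd/C, Ph2S (cat.), EtOAc, rt
Reagents that add atoms: none
Why: Catalytic hydrogenation over sulfide-poisoned Pd/C should saturate the disubstituted alkene while sparing the aryl benzyl ether, and removing the styrene here keeps an acid-labile cinnamyl-type C–O bond out of steps 13 and 14.

Step 10
Reactants: 14 5-bromo-2-hydroxy-3-methoxybenzaldehyde
Product: 16 5-bromo-3-methoxybenzene-1,2-diol, via aryl formate 15 (not isolated)
Conditions: 30% H2O2, aqueous NaOH, 0 °C → rt, under N2; then HCl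
Reagents that add atoms: hydrogen peroxide, OO
Why: Dakin oxidation, in which the ortho-phenoxide-activated aldehyde adds hydroperoxide, aryl migration gives formate 15 and hydrolysis in the same flask releases the catechol.

Step 11
Reactants: 16 5-bromo-3-methoxybenzene-1,2-diol
Product: 17 1,2-bis(benzyloxy)-5-bromo-3-methoxybenzene
Conditions: BnBr, K2CO3, DMF, rt → 60 °C
Reagents that add atoms: benzyl bromide, BrCc1ccccc1
Why: Williamson etherification of both phenols gives benzyl ethers that tolerate aryllithium and acidic steps and are removed by hydrogenolysis at the end.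

Step 12
Reactants: 17 1,2-bis(benzyloxy)-5-bromo-3-methoxybenzene; 13 (3S,5S)-7-[4-(benzyloxy)-3-methoxyphenyl]-3,5-bis(tert-butyldimethylsilyloxy)-N-methoxy-N-methylheptanamide
Product: 19 (3S,5S)-1-[3,4-bis(benzyloxy)-5-methoxyphenyl]-7-[4-(benzyloxy)-3-methoxyphenyl]-3,5-bis(tert-butyldimethylsilyloxy)heptan-1-one, via aryllithium 18 (not isolated)
Conditions: 17, n-BuLi, THF, −78 °C; then 13, −78 → −20 °C; aqueous NH4Cl
Reagents that add atoms: none
Why: Bromine–lithium exchange gives aryllithium 18, which adds only once to the Weinreb amide because the chelated tetrahedral adduct survives until work-up (Weinreb ketone synthesis).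

Step 13
Reactants: 19 (3S,5S)-1-[3,4-bis(benzyloxy)-5-methoxyphenyl]-7-[4-(benzyloxy)-3-methoxyphenyl]-3,5-bis(tert-butyldimethylsilyloxy)heptan-1-one
Product: 20 (3S,5S)-1-[3,4-bis(benzyloxy)-5-methoxyphenyl]-7-[4-(benzyloxy)-3-methoxyphenyl]-3,5-dihydroxyheptan-1-one
Conditions: HF·pyridine, pyridine, THF, 0 °C → rt
Reagents that add atoms: none
Why: Buffered acidic fluoride desilylation should free both hydroxyls without the E1cB elimination or retro-aldol cleavage that a basic fluoride source would risk for a β-oxygenated aryl ketone.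

Step 14
Reactants: 20 (3S,5S)-1-[3,4-bis(benzyloxy)-5-methoxyphenyl]-7-[4-(benzyloxy)-3-methoxyphenyl]-3,5-dihydroxyheptan-1-one
Product: 23 (2S,4S,6S)-2-[3,4-bis(benzyloxy)-5-methoxyphenyl]-6-{2-[4-(benzyloxy)-3-methoxyphenyl]ethyl}oxan-4-ol, via lactol 21 (not isolated), via oxocarbenium ion 22 (not isolated)
Conditions: Et3SiH (5 equiv), BF3·OEt2 (3 equiv), CH2Cl2/MeCN, −40 → −10 °C
Reagents that add atoms: none
Why: Only the C5 hydroxyl of the heptanone can close a six-membered lactol 21, BF3 ionises it to oxocarbenium ion 22, and the silane delivers hydride axially to the half-chair that holds the arylethyl chain pseudo-equatorial and the C4 hydroxyl pseudo-axial, which should set C6 cis to C2 (ionic hydrogenation of a lactol).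

Step 15
Reactants: 23 (2S,4S,6S)-2-[3,4-bis(benzyloxy)-5-methoxyphenyl]-6-{2-[4-(benzyloxy)-3-methoxyphenyl]ethyl}oxan-4-ol
Product: 24 (2S,4S,6S)-2-[3,4-bis(benzyloxy)-5-methoxyphenyl]-6-{2-[4-(benzyloxy)-3-methoxyphenyl]ethyl}oxan-4-yl acetate
Conditions: Ac2O, pyridine, DMAP (cat.), CH2Cl2, rt
Reagents that add atoms: acetic anhydride, CC(=O)OC(C)=O
Why: DMAP-catalysed acetylation meets a single free hydroxyl, the axial secondary alcohol, because all three phenols are still benzyl ethers.

Step 16
Reactants: 24 (2S,4S,6S)-2-[3,4-bis(benzyloxy)-5-methoxyphenyl]-6-{2-[4-(benzyloxy)-3-methoxyphenyl]ethyl}oxan-4-yl acetate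
Product: 25 (2S,4S,6S)-2-(3,4-dihydroxy-5-methoxyphenyl)-6-[2-(4-hydroxy-3-methoxyphenyl)ethyl]oxan-4-yl acetate
Conditions: H2 (1 atm), 10% Pd/C, EtOAc, rt
Reagents that add atoms: none
Why: Neutral hydrogenolysis of the three aryl benzyl ethers over Pd/C should be much faster than cleavage of the benzylic ring C–O bond and leaves the acetate untouched.

**Compound list**

1 | phloroglucinol | Oc1cc(O)cc(O)c1 | starting material
2 | all-cis-cyclohexane-1,3,5-triol | O[C@H]1C[C@@H](O)C[C@@H](O)C1 | intermediate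
3 | all-cis-3,5-bis(tert-butyldimethylsilyloxy)cyclohexan-1-ol | O[C@H]1C[C@@H](O[Si](C)(C)C(C)(C)C)C[C@@H](O[Si](C)(C)C(C)(C)C)C1 | intermediate
4 | (3R,5S)-3,5-bis(tert-butyldimethylsilyloxy)cyclohexan-1-one (meso, cis) | O=C1C[C@H](O[Si](C)(C)C(C)(C)C)C[C@H](O[Si](C)(C)C(C)(C)C)C1 | intermediate
5 | Criegee adduct, 1-hydroxy-cis-3,5-bis(tert-butyldimethylsilyloxy)cyclohexyl 3-chloroperoxybenzoate (peroxy carbon not defined) | OC1(OOC(=O)c2cccc(Cl)c2)C[C@H](O[Si](C)(C)C(C)(C)C)C[C@H](O[Si](C)(C)C(C)(C)C)C1 | intermediate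
6 | (4S,6R)-4,6-bis(tert-butyldimethylsilyloxy)oxepan-2-one | O=C1C[C@@H](O[Si](C)(C)C(C)(C)C)C[C@@H](O[Si](C)(C)C(C)(C)C)CO1 | intermediate
7 | (3S,5R)-3,5-bis(tert-butyldimethylsilyloxy)-6-hydroxy-N-methoxy-N-methylhexanamide | CON(C)C(=O)C[C@@H](O[Si](C)(C)C(C)(C)C)C[C@@H](O[Si](C)(C)C(C)(C)C)CO | intermediate
8 | (3S,5R)-3,5-bis(tert-butyldimethylsilyloxy)-N-methoxy-N-methyl-6-oxohexanamide | CON(C)C(=O)C[C@@H](O[Si](C)(C)C(C)(C)C)C[C@@H](O[Si](C)(C)C(C)(C)C)C=O | intermediate
9 | [4-(benzyloxy)-3-methoxyphenyl]methanol | COc1cc(CO)ccc1OCc1ccccc1 | starting material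
10 | [4-(benzyloxy)-3-methoxybenzyl]triphenylphosphonium bromide | COc1cc(C[P+](c2ccccc2)(c2ccccc2)c2ccccc2)ccc1OCc1ccccc1.[Br-] | intermediate
11 | ylide, [4-(benzyloxy)-3-methoxybenzylidene]triphenylphosphorane | COc1cc(C=P(c2ccccc2)(c2ccccc2)c2ccccc2)ccc1OCc1ccccc1 | intermediate
12 | (3S,5R)-7-[4-(benzyloxy)-3-methoxyphenyl]-3,5-bis(tert-butyldimethylsilyloxy)-N-methoxy-N-methylhept-6-enamide (E/Z mixture) | CON(C)C(=O)C[C@@H](O[Si](C)(C)C(C)(C)C)C[C@@H](O[Si](C)(C)C(C)(C)C)C=Cc1ccc(OCc2ccccc2)c(OC)c1 | intermediate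
13 | (3S,5S)-7-[4-(benzyloxy)-3-methoxyphenyl]-3,5-bis(tert-butyldimethylsilyloxy)-N-methoxy-N-methylheptanamide | CON(C)C(=O)C[C@@H](O[Si](C)(C)C(C)(C)C)C[C@@H](O[Si](C)(C)C(C)(C)C)CCc1ccc(OCc2ccccc2)c(OC)c1 | intermediate
14 | 5-bromo-2-hydroxy-3-methoxybenzaldehyde | COc1cc(Br)cc(C=O)c1O | starting material
15 | aryl formate, 5-bromo-2-hydroxy-3-methoxyphenyl formate | COc1cc(Br)cc(OC=O)c1O | intermediate
16 | 5-bromo-3-methoxybenzene-1,2-diol | COc1cc(Br)cc(O)c1O | intermediate
17 | 1,2-bis(benzyloxy)-5-bromo-3-methoxybenzene | COc1cc(Br)cc(OCc2ccccc2)c1OCc1ccccc1 | intermediate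
18 | aryllithium, [3,4-bis(benzyloxy)-5-methoxyphenyl]lithium | [Li]c1cc(OC)c(OCc2ccccc2)c(OCc2ccccc2)c1 | intermediate
19 | (3S,5S)-1-[3,4-bis(benzyloxy)-5-methoxyphenyl]-7-[4-(benzyloxy)-3-methoxyphenyl]-3,5-bis(tert-butyldimethylsilyloxy)heptan-1-one | COc1cc(cc(OCc2ccccc2)c1OCc1ccccc1)C(=O)C[C@@H](O[Si](C)(C)C(C)(C)C)C[C@@H](O[Si](C)(C)C(C)(C)C)CCc1ccc(OCc2ccccc2)c(OC)c1 | intermediate
20 | (3S,5S)-1-[3,4-bis(benzyloxy)-5-methoxyphenyl]-7-[4-(benzyloxy)-3-methoxyphenyl]-3,5-dihydroxyheptan-1-one | COc1cc(cc(OCc2ccccc2)c1OCc1ccccc1)C(=O)C[C@@H](O)C[C@@H](O)CCc1ccc(OCc2ccccc2)c(OC)c1 | intermediate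
21 | lactol, (4S,6S)-2-[3,4-bis(benzyloxy)-5-methoxyphenyl]-6-{2-[4-(benzyloxy)-3-methoxyphenyl]ethyl}oxane-2,4-diol (anomeric mixture) | COc1cc(CC[C@H]2C[C@H](O)CC(O)(c3cc(OCc4ccccc4)c(OCc4ccccc4)c(OC)c3)O2)ccc1OCc1ccccc1 | intermediate
22 | oxocarbenium ion, (2S,4S)-6-[3,4-bis(benzyloxy)-5-methoxyphenyl]-2-{2-[4-(benzyloxy)-3-methoxyphenyl]ethyl}-4-hydroxy-3,4-dihydro-2H-pyran-1-ium | COc1cc(CC[C@H]2C[C@H](O)CC(c3cc(OCc4ccccc4)c(OCc4ccccc4)c(OC)c3)=[O+]2)ccc1OCc1ccccc1 | intermediate
23 | (2S,4S,6S)-2-[3,4-bis(benzyloxy)-5-methoxyphenyl]-6-{2-[4-(benzyloxy)-3-methoxyphenyl]ethyl}oxan-4-ol | COc1cc(CC[C@H]2C[C@H](O)C[C@@H](c3cc(OCc4ccccc4)c(OCc4ccccc4)c(OC)c3)O2)ccc1OCc1ccccc1 | intermediate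
24 | (2S,4S,6S)-2-[3,4-bis(benzyloxy)-5-methoxyphenyl]-6-{2-[4-(benzyloxy)-3-methoxyphenyl]ethyl}oxan-4-yl acetate | COc1cc(CC[C@H]2C[C@H](OC(C)=O)C[C@@H](c3cc(OCc4ccccc4)c(OCc4ccccc4)c(OC)c3)O2)ccc1OCc1ccccc1 | intermediate
25 | (2S,4S,6S)-2-(3,4-dihydroxy-5-methoxyphenyl)-6-[2-(4-hydroxy-3-methoxyphenyl)ethyl]oxan-4-yl acetate | COc1cc(CC[C@H]2C[C@H](OC(C)=O)C[C@@H](c3cc(O)c(O)c(OC)c3)O2)ccc1O | target

**Totals.** Total step count: 16. Longest linear sequence: 13 steps (1 → 25 through steps 1–6, 8, 9, 12–16).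

**Steps most likely to fail**

Step 4. The catalyst may discriminate poorly between the two enantiotopic migrating CH2 groups, or the Lewis acid may promote β-elimination of a silyloxy group. The fallback sets out from ketone 4 and rejoins the route at aldehyde 8, bypassing 6 and 7. Enantioselective deprotonation with a chiral lithium amide (lithium (R,R)- or (S,S)-bis(1-phenylethyl)amide, TMSCl present in situ, THF, −100 °C) should give the silyl enol ether (3R,5S)-3,5-bis(tert-butyldimethylsilyloxy)-1-(trimethylsilyloxy)cyclohex-1-ene F1. Ozonolysis (O3, CH2Cl2/MeOH, −78 °C; Me2S) cleaves the C1=C2 bond to the oxo acid (3S,5R)-3,5-bis(tert-butyldimethylsilyloxy)-6-oxohexanoic acid F2. Carbodiimide coupling with N,O-dimethylhydroxylamine (EDC·HCl, MeNHOMe·HCl, N-methylmorpholine, CH2Cl2) then gives 8.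

Step 14. Hydride delivery may lose facial control, or the newly formed benzylic C6–O1 bond may ionise under the Lewis acid and be reduced further. The fallback sets out from 20 and rejoins at 23. NaBH4 (MeOH, 0 °C) reduces the ketone to the triol (3S,5S)-1-[3,4-bis(benzyloxy)-5-methoxyphenyl]-7-[4-(benzyloxy)-3-methoxyphenyl]heptane-1,3,5-triol F3 as a mixture of C1 epimers. Catalytic acid (TsOH·H2O, CH2Cl2, rt) ionises the electron-rich benzylic alcohol and the C5 hydroxyl closes the oxane under thermodynamic control. Both epimers should converge on the 2,6-diequatorial ether 23, with no hydride source present.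

Step 16. Hydrogenolytic opening of the oxane at the benzylic C6–O1 bond may compete with O-debenzylation. The fallback sets out from alcohol 23 and rejoins at target 25. Non-reductive debenzylation (BCl3, pentamethylbenzene, CH2Cl2, −78 °C) should give the tetrol (2S,4S,6S)-2-(3,4-dihydroxy-5-methoxyphenyl)-6-[2-(4-hydroxy-3-methoxyphenyl)ethyl]oxan-4-ol F4. Peracetylation (Ac2O, pyridine, rt) gives the tetraacetate (2S,4S,6S)-2-(3,4-diacetoxy-5-methoxyphenyl)-6-[2-(4-acetoxy-3-methoxyphenyl)ethyl]oxan-4-yl acetate F5. Chemoselective cleavage of the three aryl acetates (NH4OAc, aqueous MeOH, rt), which an alkyl acetate should survive, gives 25.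

Further compounds
F1 | step 4 | (3R,5S)-3,5-bis(tert-butyldimethylsilyloxy)-1-(trimethylsilyloxy)cyclohex-1-ene | C[Si](C)(C)OC1=C[C@H](O[Si](C)(C)C(C)(C)C)C[C@H](O[Si](C)(C)C(C)(C)C)C1
F2 | step 4 | (3S,5R)-3,5-bis(tert-butyldimethylsilyloxy)-6-oxohexanoic acid | OC(=O)C[C@@H](O[Si](C)(C)C(C)(C)C)C[C@@H](O[Si](C)(C)C(C)(C)C)C=O
F3 | step 14 | (3S,5S)-1-[3,4-bis(benzyloxy)-5-methoxyphenyl]-7-[4-(benzyloxy)-3-methoxyphenyl]heptane-1,3,5-triol (both C1 epimers) | COc1cc(cc(OCc2ccccc2)c1OCc1ccccc1)C(O)C[C@@H](O)C[C@@H](O)CCc1ccc(OCc2ccccc2)c(OC)c1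
F4 | step 16 | (2S,4S,6S)-2-(3,4-dihydroxy-5-methoxyphenyl)-6-[2-(4-hydroxy-3-methoxyphenyl)ethyl]oxan-4-ol | COc1cc(CC[C@H]2C[C@H](O)C[C@@H](c3cc(O)c(O)c(OC)c3)O2)ccc1O
F5 | step 16 | (2S,4S,6S)-2-(3,4-diacetoxy-5-methoxyphenyl)-6-[2-(4-acetoxy-3-methoxyphenyl)ethyl]oxan-4-yl acetate | COc1cc(CC[C@H]2C[C@H](OC(C)=O)C[C@@H](c3cc(OC(C)=O)c(OC(C)=O)c(OC)c3)O2)ccc1OC(C)=O
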